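**Plan**
1. Cuts: the phenol is unmasked last. The oxolane is opened at the benzylic ether bond O1–C2 to give an acyclic triol. The chain is then cut at C2–C3 and at the bond from C4 to the ring B benzylic carbon.
2. Enabling feature: in the oxolane (O1, C2 with ring A, C3 with CH2OH, C4 with the ring B benzyl group, C5), C3 and C4 are the β and α carbons of a 5-alkoxybutenolide. C5 is its carbonyl carbon and the CH2OH carbon is its acetal carbon. C2 is at the ketone level, so it can be delivered as an acyl anion.
3. Forward order: butenolide, ring A dithiane and ring B benzylic bromide are joined in one flask. The lactone serves only as a template and is opened by hydride. The single ring of the target, the oxolane, is closed in the penultimate step by O1–C2 bond formation.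
4. Stereochemistry: (−)-menthol plus crystallisation fixes the acetal centre. This centre sends the dithiane anion to the opposite face and sets C3. The dithianyl group then sends the bromide to the opposite face and sets C4. The relationship is trans on the lactone but reads 3,4-cis once C2 replaces the CH2OH carbon as ring neighbour. C2 is set in the cyclisation, where ring A settles trans to the C3 substituent.

Key step: step 6

Locants: O1 and C2–C5 refer to the oxolane of the target. Ring A is the 3,4-dimethoxyphenyl group on C2. Ring B is the aryl ring of the benzyl group on C4. Lactone locants are marked as such.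
Assumption: the carbinol carbon formed in step 8 arises as a mixture of epimers and is drawn without a descriptor. Ionisation in step 9 erases it.

Step 1
Reactants: 1 furfural
Product: 3 5-hydroxyfuran-2(5H)-one (racemic), via furfural endoperoxide 2 (not isolated)
Conditions: O2, rose bengal (cat.), hν (visible), MeOH, 20 °C
Reagents that add atoms: dioxygen, O=O
Why: In this dye-sensitised photooxygenation, singlet oxygen adds [4+2] across the furan diene to give 2, and methanol then removes the formyl group with O–O cleavage, a standard preparative entry to this configurationally labile hemiacetal, so no stereocentre is at stake.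

Step 2
Reactants: 3 5-hydroxyfuran-2(5H)-one; 4 (−)-menthol
Product: 5 (5R)-5-[(1R,2S,5R)-menthyloxy]furan-2(5H)-one
Conditions: CSA (cat.), toluene, reflux, azeotropic removal of water; crystallisation from hexane, mother liquor re-equilibrated with CSA and recrystallised
Reagents that add atoms: none
Why: Acid-catalysed acetalisation with the chiral-pool alcohol gives two acetal epimers that interconvert under acid, and only the (5R) epimer crystallises, so crystallisation with recycling of the liquor sets this stereocentre.

Step 3
Reactants: 6 veratraldehyde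
Product: 7 2-(3,4-dimethoxyphenyl)-1,3-dithiane
Conditions: HS(CH2)3SH, BF3·OEt2 (cat.), CH2Cl2, 0 °C → rt
Reagents that add atoms: propane-1,3-dithiol, SCCCS
Why: Lewis-acid-catalysed thioacetalisation of an aromatic aldehyde is routine and turns the formyl carbon (future C2) into an acyl-anion equivalent (dithiane umpolung).

Step 4
Reactants: 8 4-(benzyloxy)-3-methoxybenzaldehyde
Product: 9 4-(benzyloxy)-3-methoxybenzyl alcohol
Conditions: NaBH4, MeOH/THF, 0 °C
Reagents that add atoms: none
Why: This is a borohydride reduction of an aromatic aldehyde, to which the benzyl and methyl ethers are inert.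

Step 5
Reactants: 9 4-(benzyloxy)-3-methoxybenzyl alcohol
Product: 10 4-(benzyloxy)-3-methoxybenzyl bromide
Conditions: PBr3, Et2O, 0 °C; used at once without chromatography
Reagents that add atoms: phosphorus tribromide, BrP(Br)Br
Why: Bromide displaces the phosphite ester of an electron-rich benzylic alcohol rapidly at 0 °C, and immediate use avoids decay of the labile bromide.

Step 6
Reactants: 7 2-(3,4-dimethoxyphenyl)-1,3-dithiane; 5 (5R)-5-[(1R,2S,5R)-menthyloxy]furan-2(5H)-one; 10 4-(benzyloxy)-3-methoxybenzyl bromide
Product: 13 (3R,4R,5R)-3-[4-(benzyloxy)-3-methoxybenzyl]-4-[2-(3,4-dimethoxyphenyl)-1,3-dithian-2-yl]-5-[(1R,2S,5R)-menthyloxy]oxolan-2-one (trans,trans), via lithiated dithiane 11 (not isolated), via lithium enolate 12 (not isolated)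
Conditions: 7, n-BuLi, THF, −78 → −20 °C; 5, THF, −78 °C; then 10, DMPU, −78 °C → rt
Reagents that add atoms: none
Why: n-BuLi removes the acidic C–H of 7 to give the sulfur- and aryl-stabilised carbanion 11, which adds to the β carbon of 5 (Michael addition, forming C2–C3) to give enolate 12, and 12 then displaces bromide from 10 at its α carbon (SN2 alkylation, forming the bond from C4 to the ring B benzylic carbon). The closest known reaction type is the three-component tandem conjugate addition–enolate alkylation of 5-alkoxybutenolides with lithiated aryl dithioacetals and benzylic halides, an established entry to dibenzylbutyrolactone lignans. No ring is closed; the lactone is only the template on which both bonds are made. The β stereocentre (future C3) is controlled by the acetal carbon of 5, whose menthyloxy group screens one face of the flat ring so that 11 enters anti to it, and the α stereocentre (future C4) is controlled by the very large dithianyl group just installed, so the bromide approaches the enolate from the opposite face. The step needs 1,4- over 1,2-addition, which is secured by the soft, delocalised and hindered carbanion, whose carbonyl addition is reversible while its conjugate addition is not. It also needs clean C-monoalkylation, which is secured by the reactive benzylic bromide, by DMPU loosening the enolate aggregates and by the shielded remaining α-hydrogen of 13.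

Step 7
Reactants: 13 tandem adduct
Product: 14 (3R,4R,5R)-3-[4-(benzyloxy)-3-methoxybenzyl]-4-(3,4-dimethoxybenzoyl)-5-[(1R,2S,5R)-menthyloxy]oxolan-2-one
Conditions: MeI (excess), CaCO3, MeCN/H2O, 40 °C
Reagents that add atoms: water, O
Why: In this alkylative dithiane hydrolysis, S-methylation makes sulfur a leaving group, water captures the thionium ion stabilised by ring A, and the CaCO3 buffer keeps the medium near neutral so that the lactone, the menthyl acetal and the epimerisable centre next to the new ketone stay untouched.

Step 8
Reactants: 14 keto lactone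
Product: 15 (2R,3R)-2-[4-(benzyloxy)-3-methoxybenzyl]-3-[(3,4-dimethoxyphenyl)(hydroxy)methyl]butane-1,4-diol (both carbinol epimers)
Conditions: LiAlH4, THF, 0 °C → rt; non-acidic aqueous work-up
Reagents that add atoms: none
Why: In this exhaustive hydride reduction, LiAlH4 reduces the ketone and the lactone, and the hemiacetal alkoxide so released expels menthoxide to give an aldehyde that is reduced as well, which delivers the triol and recoverable menthol without touching C3 or C4.

Step 9
Reactants: 15 triol
Product: 16 [(2S,3R,4R)-4-[4-(benzyloxy)-3-methoxybenzyl]-2-(3,4-dimethoxyphenyl)oxolan-3-yl]methanol (2,3-trans, 3,4-cis)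
Conditions: CSA (cat.), CH2Cl2, 0 °C; Et3N quench at full conversion
Reagents that add atoms: none
Why: In this acid-catalysed dehydrative etherification of SN1 type, both carbinol epimers ionise to the same benzylic cation stabilised by the para methoxy group of ring A, only the C5 hydroxyl can reach it through a five-membered transition state (the C3 hydroxymethyl would give an oxetane), and the closure, reversible under the conditions, puts ring A trans to the C3 substituent and so sets (2S), while catalytic acid, low temperature and an early quench keep ring B from competing as a carbon nucleophile.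

Step 10
Reactants: 16 benzyl ether
Product: 17 4-{[(3R,4R,5S)-5-(3,4-dimethoxyphenyl)-4-(hydroxymethyl)oxolan-3-yl]methyl}-2-methoxyphenol (target; oxolane locants 2S,3R,4R)
Conditions: H2 (1 atm), 10% Pd/C, EtOAc, rt; stopped after one equivalent of H2
Reagents that add atoms: none
Why: Catalytic hydrogenolysis of an aryl benzyl ether is much faster than cleavage of the cyclic benzylic O1–C2 bond in a neutral aprotic solvent, so the phenol should be freed with all three stereocentres untouched.

**Compound list**
1 | furfural | O=Cc1ccco1 | starting material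
2 | furfural endoperoxide, 2,3,7-trioxabicyclo[2.2.1]hept-5-ene-1-carbaldehyde (racemic, not isolated) | O=CC12OOC(C=C1)O2 | intermediate
3 | 5-hydroxyfuran-2(5H)-one (racemic) | O=C1C=CC(O)O1 | intermediate
4 | (−)-menthol, (1R,2S,5R) | C[C@@H]1CC[C@H]([C@@H](C1)O)C(C)C | starting material
5 | (5R)-5-[(1R,2S,5R)-menthyloxy]furan-2(5H)-one | O=C1C=C[C@H](O[C@@H]2C[C@H](C)CC[C@H]2C(C)C)O1 | intermediate
6 | veratraldehyde | COc1ccc(C=O)cc1OC | starting material
7 | 2-(3,4-dimethoxyphenyl)-1,3-dithiane | COc1ccc(C2SCCCS2)cc1OC | intermediate
8 | 4-(benzyloxy)-3-methoxybenzaldehyde | COc1cc(C=O)ccc1OCc1ccccc1 | starting material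
9 | 4-(benzyloxy)-3-methoxybenzyl alcohol | COc1cc(CO)ccc1OCc1ccccc1 | intermediate
10 | 4-(benzyloxy)-3-methoxybenzyl bromide | COc1cc(CBr)ccc1OCc1ccccc1 | intermediate
11 | 2-lithio-2-(3,4-dimethoxyphenyl)-1,3-dithiane (not isolated) | [Li]C1(c2ccc(OC)c(OC)c2)SCCCS1 | intermediate
12 | lithium enolate of the (4R,5R) Michael adduct (not isolated) | [Li]OC1=C[C@@H](C2(c3ccc(OC)c(OC)c3)SCCCS2)[C@H](O[C@@H]4C[C@H](C)CC[C@H]4C(C)C)O1 | intermediate
13 | (3R,4R,5R)-3-[4-(benzyloxy)-3-methoxybenzyl]-4-[2-(3,4-dimethoxyphenyl)-1,3-dithian-2-yl]-5-[(1R,2S,5R)-menthyloxy]oxolan-2-one | COc1cc(C[C@H]2C(=O)O[C@@H](O[C@@H]3C[C@H](C)CC[C@H]3C(C)C)[C@@H]2C4(c5ccc(OC)c(OC)c5)SCCCS4)ccc1OCc1ccccc1 | intermediate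
14 | (3R,4R,5R)-3-[4-(benzyloxy)-3-methoxybenzyl]-4-(3,4-dimethoxybenzoyl)-5-[(1R,2S,5R)-menthyloxy]oxolan-2-one | COc1cc(C[C@H]2C(=O)O[C@@H](O[C@@H]3C[C@H](C)CC[C@H]3C(C)C)[C@@H]2C(=O)c4ccc(OC)c(OC)c4)ccc1OCc1ccccc1 | intermediate
15 | (2R,3R)-2-[4-(benzyloxy)-3-methoxybenzyl]-3-[(3,4-dimethoxyphenyl)(hydroxy)methyl]butane-1,4-diol, carbinol epimers | COc1cc(C[C@@H](CO)[C@H](CO)C(O)c2ccc(OC)c(OC)c2)ccc1OCc1ccccc1 | intermediate
16 | [(2S,3R,4R)-4-[4-(benzyloxy)-3-methoxybenzyl]-2-(3,4-dimethoxyphenyl)oxolan-3-yl]methanol | COc1cc(C[C@H]2CO[C@H](c3ccc(OC)c(OC)c3)[C@H]2CO)ccc1OCc1ccccc1 | intermediate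
17 | 4-{[(3R,4R,5S)-5-(3,4-dimethoxyphenyl)-4-(hydroxymethyl)oxolan-3-yl]methyl}-2-methoxyphenol | COc1cc(C[C@H]2CO[C@H](c3ccc(OC)c(OC)c3)[C@H]2CO)ccc1O | target

Total step count: 10.
Longest linear sequence: 7 steps (1, 2, 6, 7, 8, 9, 10 from furfural; equally 4, 5, 6, 7, 8, 9, 10 from 8).

**Three steps most likely to fail**

Step 6 (tandem addition–alkylation).
- Risk: the hindered enolate may be captured too slowly. Proton exchange with the product, a second alkylation or decay of the labile bromide on warming would then erode the one-pot process. Competing attack at the lactone carbonyl is the lesser danger.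
- Fallback: the two bond formations are separated. Setting out from 5 (with 7), the conjugate addition is run alone. The enolate is protonated at −78 °C with aqueous NH4Cl to give the Michael adduct (4R,5R)-4-[2-(3,4-dimethoxyphenyl)-1,3-dithian-2-yl]-5-[(1R,2S,5R)-menthyloxy]oxolan-2-one F1, which can be purified by crystallisation. F1 is then deprotonated with exactly one equivalent of LiN(SiMe3)2 in THF/DMPU at −78 °C. Alkylation with freshly made 10, again anti to the dithianyl group, rejoins the route at 13.

Step 7 (dithiane unmasking).
- Risk: S-alkylation at the crowded dithiane may be slow. Once the carbonyl group is free, enolisation toward lactone C4 may cause epimerisation or β-elimination of the lactone carboxylate from the acetal carbon.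
- Fallback: the order of events is changed so that the ketone appears only after the acyloxy acetal is gone. Setting out from 13, LiAlH4 in THF reduces the lactone and the acetal while the dithiane stays inert. This gives (2R,3R)-2-[4-(benzyloxy)-3-methoxybenzyl]-3-[2-(3,4-dimethoxyphenyl)-1,3-dithian-2-yl]butane-1,4-diol F2. Oxidative unmasking with PhI(OCOCF3)2 in aqueous MeCN at 0 °C gives the keto diol (2R,3R)-4-[4-(benzyloxy)-3-methoxyphenyl]-1-(3,4-dimethoxyphenyl)-2,3-bis(hydroxymethyl)butan-1-one F3. F3 is reduced at once with NaBH4 in MeOH and rejoins the route at 15.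

Step 9 (oxolane closure).
- Risk: ring B may capture the benzylic cation irreversibly in a Friedel–Crafts reaction at the position para to its methoxy group, closing a six-membered carbocycle. This takes over once acid strength or time is exceeded. Stopping early may in turn leave the equilibration at C2 incomplete.
- Fallback: the nucleophilic position is blocked. Setting out from 14, in which the carbonyl group deactivates ring A, NBS in MeCN at 0 °C in the dark should brominate only ring B, para to its methoxy group. This gives (3R,4R,5R)-3-[4-(benzyloxy)-2-bromo-5-methoxybenzyl]-4-(3,4-dimethoxybenzoyl)-5-[(1R,2S,5R)-menthyloxy]oxolan-2-one F4. LiAlH4 in THF at 0 °C gives (2R,3R)-2-[4-(benzyloxy)-2-bromo-5-methoxybenzyl]-3-[(3,4-dimethoxyphenyl)(hydroxy)methyl]butane-1,4-diol F5. The CSA cyclisation can now be driven to equilibrium and gives [(2S,3R,4R)-4-[4-(benzyloxy)-2-bromo-5-methoxybenzyl]-2-(3,4-dimethoxyphenyl)oxolan-3-yl]methanol F6. H2, Pd/C and NaOAc in EtOAc/MeOH then remove the bromine and the benzyl group together, and the route is rejoined at 17.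

**Further compounds**
F1 | step 6 | (4R,5R)-4-[2-(3,4-dimethoxyphenyl)-1,3-dithian-2-yl]-5-[(1R,2S,5R)-menthyloxy]oxolan-2-one | O=C1C[C@@H](C2(c3ccc(OC)c(OC)c3)SCCCS2)[C@H](O[C@@H]4C[C@H](C)CC[C@H]4C(C)C)O1
F2 | step 7 | (2R,3R)-2-[4-(benzyloxy)-3-methoxybenzyl]-3-[2-(3,4-dimethoxyphenyl)-1,3-dithian-2-yl]butane-1,4-diol | COc1cc(C[C@@H](CO)[C@H](CO)C2(c3ccc(OC)c(OC)c3)SCCCS2)ccc1OCc1ccccc1
F3 | step 7 | (2R,3R)-4-[4-(benzyloxy)-3-methoxyphenyl]-1-(3,4-dimethoxyphenyl)-2,3-bis(hydroxymethyl)butan-1-one | COc1cc(C[C@@H](CO)[C@H](CO)C(=O)c2ccc(OC)c(OC)c2)ccc1OCc1ccccc1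
F4 | step 9 | (3R,4R,5R)-3-[4-(benzyloxy)-2-bromo-5-methoxybenzyl]-4-(3,4-dimethoxybenzoyl)-5-[(1R,2S,5R)-menthyloxy]oxolan-2-one | COc1cc(C[C@H]2C(=O)O[C@@H](O[C@@H]3C[C@H](C)CC[C@H]3C(C)C)[C@@H]2C(=O)c4ccc(OC)c(OC)c4)c(Br)cc1OCc1ccccc1
F5 | step 9 | (2R,3R)-2-[4-(benzyloxy)-2-bromo-5-methoxybenzyl]-3-[(3,4-dimethoxyphenyl)(hydroxy)methyl]butane-1,4-diol, carbinol epimers | COc1cc(C[C@@H](CO)[C@H](CO)C(O)c2ccc(OC)c(OC)c2)c(Br)cc1OCc1ccccc1
F6 | step 9 | [(2S,3R,4R)-4-[4-(benzyloxy)-2-bromo-5-methoxybenzyl]-2-(3,4-dimethoxyphenyl)oxolan-3-yl]methanol | COc1cc(C[C@H]2CO[C@H](c3ccc(OC)c(OC)c3)[C@H]2CO)c(Br)cc1OCc1ccccc1
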